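## The problem

Target 8 is a 2,2'-bipyrrole. Ring A (N1, C2–C5) and ring B (N1', C2'–C5') are joined through C2–C2', both nitrogens are free N–H, and each of the six remaining carbons (C3, C4, C5, C3', C4', C5') carries bromine. There is no stereocentre, so nothing has to be set or relayed, and any stereocentre that appears on the way is transient. The six C–Br bonds are not the difficulty: pyrrole C–H positions take up electrophilic bromine readily, and a carboxyl group on a pyrrole α-carbon can be displaced by bromine with decarboxylation. The real task is to assemble the halogen-free C8N2 core before any bromine is present, because polybrominated N–H pyrroles tolerate neither reducing metals, low-valent transition-metal catalysts, strong bases nor prolonged light. The bare bipyrrole is itself electron-rich and prone to oxidation and acid-induced oligomerisation, so each ring should keep an acceptor (an N-acyl group on ring A, a carboxyl on ring B) for as long as possible. The feature that opens the route is that ring B is a 2,5-disubstituted pyrrole with unsubstituted C3' and C4'. The unit C2'–N1'–C5' can be read as an azomethine ylide made from the formyl carbon of a pyrrole-2-carbaldehyde (which brings ring A complete) and the N–CH2 of a glycine ester. C3'–C4' is then an acetylene equivalent, and the glycine carboxyl on C5' is the place-holder of the sixth bromine.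

Locants in the discussion follow the target. In the systematic names of 6, 7 and F3 the unprimed locants fall on the carboxyl-bearing ring B.

## Retrosynthesis

**8 to 7.** All six C–Br bonds are cut in one move: five go back to C–H and the one at C5' goes back to C–CO2H. Bromination belongs at the end because it is exhaustive, so no position has to be spared and no regiochemistry arises, and because no earlier step would tolerate C–Br bonds. Taking C5'–Br back to a carboxyl instead of C–H saves a separate decarboxylation and keeps ring B deactivated until the last step. Acid 7 (1H,1'H-2,2'-bipyrrole-5-carboxylic acid) is halogen-free and far lighter than 8. The forward reaction has to deliver six equivalents of electrophilic bromine, one of them at the ipso carbon, without oxidising the product further.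

**7 to 6.** Only protecting-group bonds are cut here: the O–ethyl bond of the ester and the N–CO2tBu bond on ring A. Both groups are chosen so that hydroxide removes them together. The ester is saponified, and the carbamate on a pyrrole nitrogen behaves as an activated acyl group towards nucleophiles. An acid-labile deprotection was avoided because it would expose an electron-rich bipyrrole to acid. Ester 6 is the direct product of the key step, so this step adds no detour.

**6 to 3 and 4, through 5.** The key cut runs through C2'–C3' and C4'–C5' of ring B.
- Cutting the C2–C2' bond instead would call for a halopyrrole and a metallated pyrrole, each to be made and protected separately.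
- Cutting at N1' (a condensation of Paal–Knorr type) would call for a 1,4-dicarbonyl chain on ring A that is harder to reach than 6 itself.
- The chosen cut leaves imine 3, which holds ring A and the C2'–N1'–C5' unit, and the symmetric two-carbon partner 4.

Because 4 carries two sulfonyl leaving groups, cycloadduct 5 is already at the oxidation level of a pyrrole and aromatises by two eliminations without an oxidant. The forward reaction needs only chemoselective trapping of a catalytically generated N-metallated ylide by 4. There is no regiochemical question (4 is symmetric) and no stereochemical one (all centres of 5 are erased).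

**3 to 1 and 2.** The C=N bond is cut back to aldehyde 1 and glycine ester salt 2, both catalogue compounds. A simple dehydrating condensation is all that is asked. The electron-withdrawing carbamate on ring A keeps the formyl group reactive.

## Roads not taken

**Alternative 1:** The cut is at N1–C5 and N1'–C5', back to N,N'-[(4R,5R)-octa-1,7-diyne-4,5-diyl]bis(4-methylbenzenesulfonamide) A1, in which the C2–C2' bond already exists as the central bond of a vicinal diamine.
- Forward key step: Ph3PAuNTf2 (univalent gold), or W(CO)6 with Et3N under irradiation through a zerovalent tungsten vinylidene, would add each sulfonamide nitrogen to its terminal alkyne carbon. This would close both rings and give (2R,2'R)-1,1'-ditosyl-2,2',3,3'-tetrahydro-1H,1'H-2,2'-bipyrrole A2. Base-induced loss of two sulfinates would then give 1H,1'H-2,2'-bipyrrole A3, which would be brominated six times.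
- Merits: both rings close in one catalytic, atom-economic operation; no bond has to be made between two heteroarenes; A3 needs only C–H bromination.
- Weak points:
  - A1 is not a catalogue compound. Its diamine core would have to come from double propargyl addition to a two-carbon bis-imine, with propargyl/allenyl regiochemistry and dl/meso mixtures to manage, and probably an exchange of nitrogen substituents.
  - The two stereocentres so installed are destroyed on aromatisation.
  - The endo closure needs attack at the unsubstituted alkyne carbon. The tungsten vinylidene variant is established mainly for alkynols and needs photolysis, and two neighbouring N-sulfonyl groups crowd the second closure.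
  - The enesulfonamides in A2 are acid-labile. Loss of sulfinate from a 2,3-dihydropyrrole requires removal of the hindered C2–H and is less secure than from the 2,5-dihydro isomer.
- Comparison: this road is better in that its last step is a plain sixfold C–H bromination with no decarboxylative event. Against that the chosen plan sets four steps from catalogue materials instead of six or seven, ring closure and aromatisation in one flask, and intermediates stabilised by acceptor groups.

**Alternative 2:** The cut is at C3=C4 and C3'=C4', back to the tetraene N,N'-[(3R,4R)-hexa-1,5-diene-3,4-diyl]bis[4-methyl-N-(prop-2-en-1-yl)benzenesulfonamide] A4.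
- Forward key step: the second-generation Grubbs catalyst Cl2Ru(=CHPh)(H2IMes)(PCy3) would close each N-allyl group onto the vinyl group on its own carbon. This double ring-closing metathesis would give (2R,2'R)-1,1'-ditosyl-2,2',5,5'-tetrahydro-1H,1'H-2,2'-bipyrrole A5. KOtBu would then expel two sulfinates to give A3, followed by hexabromination.
- Merits: every single operation is textbook chemistry. Metathesis to 2,5-dihydropyrroles is fast, and sulfinate loss from N-sulfonyl 2,5-dihydropyrroles is a reliable aromatisation that needs no oxidant.
- Weak points:
  - A4 stands four or five steps from commercial material (bis-imine, double vinyl addition with dl/meso issues, sulfonylation, double allylation).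
  - An N-allyl group can also close onto the vinyl group of the neighbouring carbon to give a six-membered ring.
  - A Ru carbene is spent on a ten-carbon target, and two stereocentres are again made only to be erased.
- Comparison: step for step this is probably the most predictable of the three alternatives, and its ring closure is at least as reliable as the chosen one. The chosen plan sets against it about half the step count, no separate aromatisation step, and a key step that builds ring B directly from an aldehyde, an amino ester and a two-carbon unit.

**Alternative 3:** The cut is at N1–C2 and N1'–C2', back to N,N'-(octa-3,5-diyne-1,8-diyl)bis(4-methylbenzenesulfonamide) A7, the oxidative homocoupling product (CuCl/TMEDA/O2) of N-(but-3-yn-1-yl)-4-methylbenzenesulfonamide A6.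
- Forward key step: cationic univalent gold (Ph3PAuCl with AgOTf) would activate each alkyne, and each sulfonamide nitrogen would add 5-endo to the inner diyne carbon. This would give 1,1'-ditosyl-4,4',5,5'-tetrahydro-1H,1'H-2,2'-bipyrrole A8. Aromatisation to A3 and hexabromination would follow.
- Merits: it is the shortest alternative (about five steps). The central C–C bond comes from a robust Glaser-type coupling, no stereocentre ever appears, and the route is symmetric and catalytic throughout.
- Weak points:
  - After the first ring has closed, the second alkyne is conjugated with an enesulfonamide, so the second hydroamination is a different and less predictable event.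
  - A8 is a doubly N-substituted 2-aminodiene, which is sensitive to hydrolysis and to oligomerisation under cationic gold.
  - Going from the 4,5-dihydro level to A3 needs either an elimination across N1–C5 with little precedent, or a dehydrogenation followed by two detosylations, which adds steps.
- Comparison: in step count this road is comparable, and in symmetry and atom economy it is better. The chosen plan sets against it a key step with close precedent on aryl glycinate imines, an aromatisation built into that step, and acceptor-stabilised intermediates in place of a fragile bis-enesulfonamide.

Key step: step 2

Assumption: 1 and 4 are taken as catalogue compounds. Cycloadduct 5 is expected as a racemic mixture of diastereomers and is drawn as one 2,5-cis-3,4-trans isomer; this has no bearing on the outcome because all four centres become sp2 in the same flask.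

## Steps

Step 1
Reactants: 1 tert-butyl 2-formyl-1H-pyrrole-1-carboxylate; 2 glycine ethyl ester hydrochloride
Product: 3 tert-butyl 2-{(E)-[(2-ethoxy-2-oxoethyl)imino]methyl}-1H-pyrrole-1-carboxylate
Conditions: Et3N (1.05 equiv), MgSO4, CH2Cl2, rt; filter, concentrate, use crude
Reagents that add atoms: none
Why: Schiff-base condensation of the amine freed from 2 by Et3N with the aldehyde, MgSO4 taking up the water; the N-Boc group keeps the formyl carbon electrophilic and the less hindered E aldimine is the thermodynamic isomer. The crude imine is carried on because glycinate aldimines hydrolyse on silica.

Step 2
Reactants: 3 tert-butyl 2-{(E)-[(2-ethoxy-2-oxoethyl)imino]methyl}-1H-pyrrole-1-carboxylate (1.1 equiv); 4 (E)-1,2-bis(phenylsulfonyl)ethene (1.0 equiv)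
Product: 6 ethyl 1'-(tert-butoxycarbonyl)-1H,1'H-2,2'-bipyrrole-5-carboxylate, via bis(phenylsulfonyl)pyrrolidine cycloadduct 5 (not isolated)
Conditions: AgOAc (10 mol %), Et3N (20 mol %), THF, rt, dark, Ar; then DBU (3 equiv), rt to 45 °C
Reagents that add atoms: none
Why: AgOAc binds the imine nitrogen and the ester carbonyl of 3 in a five-membered chelate, which acidifies the glycine CH2 enough for Et3N or acetate to give the N-metallated azomethine ylide. This 4π dipole adds across the strongly electron-poor C=C of 4 in a 1,3-dipolar cycloaddition, concerted but asynchronous or in the limit a Michael addition followed by a metal-templated 5-endo-trig Mannich closure, so that C2'–C3' and C4'–C5' are formed and ring B is closed as pyrrolidine 5 in an intermolecular [3+2] mode. The closest known reaction type is the AgOAc- or univalent-copper-catalysed cycloaddition of aryl glycinate aldimines with 1,2-bis(sulfonyl)ethylenes used as acetylene equivalents, followed by base-induced loss of sulfinate to 5-arylpyrrole-2-carboxylates. DBU then removes the proton α to the ester (C5'–H) and expels the C4' sulfinate (E1cB); the enamino ester tautomerises to the 1-pyrroline, whose C4'–H is now acidic, and a second E1cB loss of the C3' sulfinate gives a 2H-pyrrole that tautomerises to aromatic 6 without any oxidant. The four stereocentres of 5 (ester and pyrrolyl cis from the W-shaped ylide, sulfonyl groups trans from the E-alkene) all become sp2 carbons, so neither facial nor endo/exo selectivity matters. The only selectivity needed is chemoselectivity: 4 is symmetric, so there is no regiochemical question, and its high electrophilicity lets the catalytically formed ylide be trapped faster than the imine can hydrolyse or self-condense. The N-Boc group keeps the ring A nitrogen from competing for the Ag cation or being deprotonated, and DBU is added only after 4 has been consumed so that the amidine does not add to the disulfone; should DBU strip part of the Boc group, the material still converges on 7 in step 3.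

Step 3
Reactants: 6 ethyl 1'-(tert-butoxycarbonyl)-1H,1'H-2,2'-bipyrrole-5-carboxylate
Product: 7 1H,1'H-2,2'-bipyrrole-5-carboxylic acid
Conditions: NaOH (5 equiv), EtOH/H2O 2:1, 80 °C, Ar; then 0 °C, 1 M HCl to pH 3–4
Reagents that add atoms: sodium hydroxide, [Na+].[OH-]
Why: Saponification of the ethyl ester (acyl–oxygen cleavage by hydroxide); the carbamate on the pyrrole nitrogen is an activated N-acyl group with pyrrolide as leaving group and is cleaved by the same reagent to tert-butanol and carbonate. Cold, mild acidification liberates the acid while avoiding acid-induced protodecarboxylation.

Step 4
Reactants: 7 1H,1'H-2,2'-bipyrrole-5-carboxylic acid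
Product: 8 3,3',4,4',5,5'-hexabromo-1H,1'H-2,2'-bipyrrole
Conditions: NBS (6.1 equiv, in portions), NaHCO3 (1.5 equiv), DMF, 0 °C to rt, dark; aq. Na2S2O3 work-up
Reagents that add atoms: N-bromosuccinimide (NBS), O=C1CCC(=O)N1Br
Why: Exhaustive electrophilic aromatic bromination of the five pyrrole C–H positions, plus ipso attack of bromine at the carboxylate-bearing C5' with loss of CO2 from the σ-complex (halodecarboxylation of a pyrrole-2-carboxylic acid). Since every position is substituted there is no regiochemical issue; bicarbonate keeps the carboxyl ionised, which favours ipso attack, and is not consumed in the overall balance.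

## Compound list

1 | tert-butyl 2-formyl-1H-pyrrole-1-carboxylate | O=Cc1cccn1C(=O)OC(C)(C)C | starting material
2 | glycine ethyl ester hydrochloride | Cl.NCC(=O)OCC | starting material
3 | tert-butyl 2-{(E)-[(2-ethoxy-2-oxoethyl)imino]methyl}-1H-pyrrole-1-carboxylate | CCOC(=O)C/N=C/c1cccn1C(=O)OC(C)(C)C | intermediate
4 | (E)-1,2-bis(phenylsulfonyl)ethene | O=S(=O)(/C=C/S(=O)(=O)c1ccccc1)c1ccccc1 | starting material
5 | ethyl 5-[1-(tert-butoxycarbonyl)-1H-pyrrol-2-yl]-3,4-bis(phenylsulfonyl)pyrrolidine-2-carboxylate (racemic; ester and pyrrolyl cis, sulfonyl groups trans, the sulfonyl next to the ester on the ester face) | N1[C@@H](C(=O)OCC)[C@@H](S(=O)(=O)c2ccccc2)[C@H](S(=O)(=O)c2ccccc2)[C@H]1c1cccn1C(=O)OC(C)(C)C | intermediate (formed in the flask in step 2, not isolated)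
6 | ethyl 1'-(tert-butoxycarbonyl)-1H,1'H-2,2'-bipyrrole-5-carboxylate | CCOC(=O)c1ccc([nH]1)-c1cccn1C(=O)OC(C)(C)C | intermediate
7 | 1H,1'H-2,2'-bipyrrole-5-carboxylic acid | OC(=O)c1ccc([nH]1)-c1ccc[nH]1 | intermediate
8 | 3,3',4,4',5,5'-hexabromo-1H,1'H-2,2'-bipyrrole | Brc1[nH]c(-c2[nH]c(Br)c(Br)c2Br)c(Br)c1Br | target

## Step count and risks

Total step count: 4. Longest linear sequence: 4 (from 1 or 2 to 8).

**Step 2 (key step).** The cycloaddition itself has close precedent; the aromatisation stage is the more likely place of failure. The base-induced sequence may halt after the first sulfinate loss, because the second elimination has to wait for an enamine-to-imine tautomerisation. Meanwhile DBU may add to residual disulfone or attack the carbamate carbonyl. The fallback sets out from 5, which is then isolated after the AgOAc stage without adding DBU. Buffered reductive elimination of the vicinal disulfone with Na(Hg) and Na2HPO4 in THF/EtOH at −20 °C (Julia-type) should give ethyl cis-5-[1-(tert-butoxycarbonyl)-1H-pyrrol-2-yl]-2,5-dihydro-1H-pyrrole-2-carboxylate F1. Dehydrogenation of this 2,5-dihydropyrrole with activated MnO2 in CH2Cl2 at rt comes back to the route at 6. The approach changes from two base-induced eliminations to a reductive elimination followed by an oxidation.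

**Step 4.** Ipso substitution at the carboxyl-bearing carbon may fall behind the C–H brominations. Once five bromines are in place both rings are deactivated, and the sequence may stop before decarboxylation. Forcing it with more reagent invites N-bromination and oxidative degradation of the product. The fallback sets out from 7 and removes the carboxyl group first, by protodecarboxylation in ethanolamine at about 170 °C under Ar, to give 1H,1'H-2,2'-bipyrrole F2 (identical with A3 of the roads not taken). Sixfold C–H bromination with NBS (6 equiv) in THF, −78 °C to rt, then comes back to the route at 8.

**Step 3.** The free acid may lose its carboxyl group by protodecarboxylation during acidification. The doubly N–H bipyrrole carboxylate may also degrade oxidatively during the prolonged heating in alkali that complete carbamate cleavage may need. The fallback sets out from 6 and changes the deprotection mode. Thermolysis (neat, 180 °C, Ar) removes the Boc group by extrusion of isobutene and CO2 and should give ethyl 1H,1'H-2,2'-bipyrrole-5-carboxylate F3. This ester can then be saponified under milder conditions (LiOH, THF/H2O, 50 °C, brief cold acidification with HCl), coming back to the route at 7. Any material that does lose CO2 in step 3 is F2, which takes up six bromines under the step 4 conditions and so still converges on 8.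

## Further compounds

F1 | step 2 | ethyl cis-5-[1-(tert-butoxycarbonyl)-1H-pyrrol-2-yl]-2,5-dihydro-1H-pyrrole-2-carboxylate (racemic) | N1[C@@H](C(=O)OCC)C=C[C@H]1c1cccn1C(=O)OC(C)(C)C
F2 | step 4 | 1H,1'H-2,2'-bipyrrole | c1c[nH]c(c1)-c1ccc[nH]1
F3 | step 3 | ethyl 1H,1'H-2,2'-bipyrrole-5-carboxylate | CCOC(=O)c1ccc([nH]1)-c1ccc[nH]1
A1 | alternative 1 | N,N'-[(4R,5R)-octa-1,7-diyne-4,5-diyl]bis(4-methylbenzenesulfonamide) | C#CC[C@@H](NS(=O)(=O)c1ccc(C)cc1)[C@@H](CC#C)NS(=O)(=O)c1ccc(C)cc1
A2 | alternative 1 | (2R,2'R)-1,1'-ditosyl-2,2',3,3'-tetrahydro-1H,1'H-2,2'-bipyrrole | C1=CC[C@@H](N1S(=O)(=O)c1ccc(C)cc1)[C@@H](CC=C2)N2S(=O)(=O)c1ccc(C)cc1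
A3 | alternative 1 | 1H,1'H-2,2'-bipyrrole | c1c[nH]c(c1)-c1ccc[nH]1
A4 | alternative 2 | N,N'-[(3R,4R)-hexa-1,5-diene-3,4-diyl]bis[4-methyl-N-(prop-2-en-1-yl)benzenesulfonamide] | C=CCN(S(=O)(=O)c1ccc(C)cc1)[C@H](C=C)[C@@H](C=C)N(S(=O)(=O)c1ccc(C)cc1)CC=C
A5 | alternative 2 | (2R,2'R)-1,1'-ditosyl-2,2',5,5'-tetrahydro-1H,1'H-2,2'-bipyrrole | C1CN(S(=O)(=O)c3ccc(C)cc3)[C@H](C=1)[C@@H](C=2)N(S(=O)(=O)c3ccc(C)cc3)CC2
A6 | alternative 3 | N-(but-3-yn-1-yl)-4-methylbenzenesulfonamide | C#CCCNS(=O)(=O)c1ccc(C)cc1
A7 | alternative 3 | N,N'-(octa-3,5-diyne-1,8-diyl)bis(4-methylbenzenesulfonamide) | Cc1ccc(cc1)S(=O)(=O)NCCC#CC#CCCNS(=O)(=O)c1ccc(C)cc1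
A8 | alternative 3 | 1,1'-ditosyl-4,4',5,5'-tetrahydro-1H,1'H-2,2'-bipyrrole | Cc1ccc(cc1)S(=O)(=O)N1CCC=C1C1=CCCN1S(=O)(=O)c1ccc(C)cc1
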